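**Retrosynthetic overview** (carotenoid numbering: ring end C1–C15, acyclic end C1′–C15′)

- The last C–C bond is C7=C8, made by Wittig olefination of a C10 cyclopentanecarbaldehyde (C1–C7, both hydroxyls as TES ethers) with the C30 ylide C8–C1′. The ylide is assembled from pseudoionone, a vinyl C2 unit, the C10 dialdehyde and a C5 phosphonate.
- The feature used: the ring C2–C3–C4–C5–C6, with C1 (CMe2O) on C2, the methyl carbinol at C5 and the exocyclic C7 on C6 between C5 and C2, is a p-menthane whose C7 has been pushed out of the ring. The aldehyde therefore comes from contraction of the C6–C7 oxirane of a p-menthane-1,8-diol: the C5–C7 bond becomes the C5–C6 bond.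
- The oxirane comes from hydroxyl-directed epoxidation of (1R,4R)-p-menth-2-ene-1,8-diol, whose ring hydroxyl is anti to the side chain. The familiar opening of limonene 1,2-oxide leads into the (1S,4R) dienol series with the hydroxyl syn, so the anti diol is taken from (+)-2-carene by epoxidation and cyclopropylcarbinyl opening with water.
- Ring order: the six-membered ring of the carene is kept; oxirane (step 1), cyclopropane opened (step 2), second oxirane (step 3), cyclopentane by contraction (step 5); no ring is formed afterwards.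

Key step: step 5

Assumption: (+)-2-carene and the C5 phosphonate ester ethyl (2E)-4-(diethoxyphosphoryl)-2-methylbut-2-enoate are treated as purchasable, and pseudoionone is used as its (3E,5E) isomer.

**Route**

Step 1
Reactants: 1 (+)-2-carene
Product: 2 (+)-trans-2-carene oxide
Conditions: mCPBA, NaHCO3, CH2Cl2, 0 °C
Reagents that add atoms: 3-chloroperoxybenzoic acid (mCPBA), O=C(OO)c1cccc(Cl)c1
Why: Prilezhaev epoxidation of the only alkene, with the peracid approaching anti to the cyclopropane and its endo methyl group, which sets the two oxirane carbons (future C5 and C7) with oxygen anti to the CMe2 bridge, the bicarbonate buffer protecting the acid-labile product.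

Step 2
Reactants: 2 (+)-trans-2-carene oxide
Product: 3 (1R,4R)-p-menth-2-ene-1,8-diol
Conditions: H2O/acetone, HClO4 (cat., pH about 3), 0 °C; NaHCO3 quench
Reagents that add atoms: water, O
Why: Acid-catalysed cyclopropylcarbinyl-to-homoallyl opening with hydration, in which the C7–O bond ionises with participation of the C6–C1 cyclopropane bond to give the C6=C7 alkene and the tertiary C1 cation that water captures, while the C5–O bond and C2 are not touched, so the C5 hydroxyl stays anti to the C2 arm.

Step 3
Reactants: 3 (1R,4R)-p-menth-2-ene-1,8-diol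
Product: 4 (1R,2S,3S,4R)-2,3-epoxy-p-menthane-1,8-diol
Conditions: VO(acac)2 (cat.), t-BuOOH, CH2Cl2, 0 °C → rt
Reagents that add atoms: tert-butyl hydroperoxide, CC(C)(C)OO
Why: Hydroxyl-directed vanadium-catalysed epoxidation of a cyclic allylic alcohol, in which the C5 hydroxyl binds the metal peroxide and delivers oxygen to its own face of C6=C7, a preference reinforced by the C2 arm on the opposite face, which sets C6 and C7 with the oxirane syn to the C5 hydroxyl and anti to the arm.

Step 4
Reactants: 4 (1R,2S,3S,4R)-2,3-epoxy-p-menthane-1,8-diol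
Product: 5 (1R,2S,3S,4R)-2,3-epoxy-1,8-bis(triethylsilyloxy)-p-menthane
Conditions: Et3SiOTf, 2,6-lutidine, CH2Cl2, −78 → −40 °C
Reagents that add atoms: triethylsilyl trifluoromethanesulfonate, CC[Si](CC)(CC)OS(=O)(=O)C(F)(F)F
Why: Silylation of both tertiary alcohols with a silyl triflate and a hindered pyridine base, which at low temperature is far faster than activation of the oxirane, sets no stereocentre and keeps both oxygens from acting as nucleophile or alkoxide donor in step 5.

Step 5
Reactants: 5 (1R,2S,3S,4R)-2,3-epoxy-1,8-bis(triethylsilyloxy)-p-menthane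
Product: 7 (1R,2R,5R)-2-methyl-2-(triethylsilyloxy)-5-[2-(triethylsilyloxy)propan-2-yl]cyclopentane-1-carbaldehyde, via bromomagnesium alkoxide of the trans-bromohydrin 6 (not isolated)
Conditions: MgBr2·OEt2 (2 equiv), toluene, 0 °C → 80 °C
Reagents that add atoms: none
Why: MgBr2 binds the oxirane and bromide opens it anti at C6 (trans-diaxial opening from the half-chair with the C2 arm equatorial) to give 6, whose chair flip places C6–Br equatorial and antiperiplanar to the C7–C5 ring bond, so that the magnesium alkoxide on C7 pushes while C5 shifts from C7 to C6 and bromide leaves (semipinacol 1,2-alkyl shift). The closest known reaction type is the MgBr2- or LiBr-mediated contraction of cyclohexene oxides to cyclopentanecarbaldehydes through the trans-bromohydrin, together with the Lewis-acid rearrangement of 2,3-epoxy silyl ethers to β-silyloxy aldehydes, in which a silyloxy-bearing carbon is likewise the migrating group. The cyclopentane is closed by contraction and not by cyclisation: a suprafacial 1,2-shift of C5 with backside displacement of bromide at C6 makes the C5–C6 bond as the C5–C7 bond breaks, and C7 leaves the ring as the formyl carbon. C6 is the one new stereocentre, and two successive inversions there (bromide, then C5) put C5 where the oxirane oxygen was and leave C7 on the opposite face, syn to the C2 arm and the C5 methyl, while C5 migrates with retention and C2 is untouched. The step needs migration of the ring bond and not of hydride, and it needs the shift to outrun re-closure: in a trans-bromohydrin the C7–H bond is gauche to C–Br in both chairs, so only the ring bond is ever antiperiplanar, and re-closure merely returns 5. Bromide attack at C7 instead would end, through migration of C2, at the same aldehyde with the same configuration, and the two TES ethers ensure that neither oxygen acts as an alkoxide donor (no 1,3-fragmentation of the C5–C7 bond, no transannular ether from the C1 oxygen) and that the product is not a free β-hydroxy aldehyde.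

Step 6
Reactants: 8 pseudoionone
Product: 9 (4E,6E)-3,7,11-trimethyldodeca-1,4,6,10-tetraen-3-ol (racemic)
Conditions: CH2=CHMgBr, THF, 0 °C; aqueous work-up
Reagents that add atoms: vinylmagnesium bromide, C=C[Mg]Br
Why: Grignard 1,2-addition to the dienone carbonyl gives the tertiary bis-allylic alcohol, whose carbinol centre is racemic and disappears in step 7.

Step 7
Reactants: 9 (4E,6E)-3,7,11-trimethyldodeca-1,4,6,10-tetraen-3-ol
Product: 10 [(2E,4E,6E)-3,7,11-trimethyldodeca-2,4,6,10-tetraen-1-yl]triphenylphosphonium bromide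
Conditions: PPh3·HBr, MeOH, rt
Reagents that add atoms: triphenylphosphine hydrobromide, [Br-].[PH+](c1ccccc1)(c1ccccc1)c1ccccc1
Why: Allylic substitution with transposition (SN1 type), in which HBr ionises the tertiary alcohol to the delocalised cation and PPh3 adds at the unhindered primary terminus, the new trisubstituted C9′=C10′ bond settling as the E isomer under thermodynamic control.

Step 8
Reactants: 10 [(2E,4E,6E)-3,7,11-trimethyldodeca-2,4,6,10-tetraen-1-yl]triphenylphosphonium bromide; 11 (2E,4E,6E)-2,7-dimethylocta-2,4,6-trienedial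
Product: 14 C25 aldehyde (all-E)-2,7,11,15,19-pentamethylicosa-2,4,6,8,10,12,14,18-octaenal, via C15 ylide 12 (not isolated), via 11′Z isomer of the C25 aldehyde 13 (not isolated)
Conditions: 11 (3 equiv), NaOMe, MeOH/CH2Cl2, 0 °C → rt; then heptane, reflux
Reagents that add atoms: none
Why: Wittig olefination of one formyl group by the semi-stabilised ylide 12, the excess of 11 holding the reaction at the mono-adduct, with the new C11′=C12′ bond formed as an E/Z mixture whose hindered Z isomer 13 relaxes to E on heating.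

Step 9
Reactants: 14 C25 aldehyde; 15 ethyl (2E)-4-(diethoxyphosphoryl)-2-methylbut-2-enoate
Product: 17 C30 ester ethyl (all-E)-2,6,11,15,19,23-hexamethyltetracosa-2,4,6,8,10,12,14,16,18,22-decaenoate, via sodium phosphonate carbanion 16 (not isolated)
Conditions: NaH, THF, 0 °C → rt
Reagents that add atoms: none
Why: Horner–Wadsworth–Emmons olefination, in which the stabilised carbanion 16 adds through its phosphorus-bearing carbon and eliminates phosphate to give the E C11=C12 bond, the E trisubstituted C9=C10 bond coming from the reagent.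

Step 10
Reactants: 17 C30 ester
Product: 18 C30 alcohol (all-E)-2,6,11,15,19,23-hexamethyltetracosa-2,4,6,8,10,12,14,16,18,22-decaen-1-ol
Conditions: i-Bu2AlH, CH2Cl2, −78 °C; aq. potassium sodium tartrate
Reagents that add atoms: none
Why: Hydride reduction of the conjugated ester with i-Bu2AlH should stop at the primary allylic alcohol at −78 °C and leave the polyene untouched.

Step 11
Reactants: 18 C30 alcohol
Product: 19 C30 phosphonium bromide [(all-E)-2,6,11,15,19,23-hexamethyltetracosa-2,4,6,8,10,12,14,16,18,22-decaen-1-yl]triphenylphosphonium bromide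
Conditions: PPh3·HBr, MeOH/CH2Cl2, rt, dark
Reagents that add atoms: triphenylphosphine hydrobromide, [Br-].[PH+](c1ccccc1)(c1ccccc1)c1ccccc1
Why: Allylic substitution (SN1 type) of the primary polyenylic alcohol by PPh3 under HBr, the delocalised cation being captured at the terminal carbon C8, which keeps the full conjugation.

Step 12
Reactants: 19 C30 phosphonium bromide; 7 (1R,2R,5R)-2-methyl-2-(triethylsilyloxy)-5-[2-(triethylsilyloxy)propan-2-yl]cyclopentane-1-carbaldehyde
Product: 22 (all-E,2R,5R,6R)-1,5-bis(triethylsilyloxy)-2,6-cyclolycopene, via C30 ylide 20 (not isolated), via 7Z isomer of the bis-TES ether 21 (not isolated)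
Conditions: 19 (1.5 equiv), NaN(SiMe3)2 (1.45 equiv), THF, −78 → 0 °C; 7, −78 °C → rt; then heptane, 80 °C, dark
Reagents that add atoms: none
Why: Wittig olefination forming C7=C8, in which the preformed, base-free semi-stabilised ylide 20 should add to the aldehyde faster than it deprotonates C6, the silyl ethers exclude retro-aldol cleavage, and the crowded 7Z isomer 21 relaxes thermally to 7E, so that no stereocentre is formed and C6 keeps its configuration.

Step 13
Reactants: 22 (all-E,2R,5R,6R)-1,5-bis(triethylsilyloxy)-2,6-cyclolycopene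
Product: 23 (all-E,2R,5R,6R)-2,6-cyclolycopene-1,5-diol (target)
Conditions: Bu4NF, THF, 0 °C → rt; crystallisation
Reagents that add atoms: none
Why: Fluoride-induced cleavage of the two tertiary triethylsilyl ethers (Si–F bond formation) under non-acidic conditions that the polyene and the tertiary carbinols tolerate, with crystallisation delivering the all-E diol.

**Compound list**

1 | (+)-2-carene, (1S,6R)-3,7,7-trimethylbicyclo[4.1.0]hept-2-ene | CC1=C[C@H]2[C@@H](CC1)C2(C)C | starting material
2 | (+)-trans-2-carene oxide, (1S,2S,3R,6R)-2,3-epoxycarane, oxirane anti to the cyclopropane | C[C@@]12CC[C@@H]3[C@@H](C3(C)C)[C@@H]1O2 | intermediate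
3 | (1R,4R)-4-(2-hydroxypropan-2-yl)-1-methylcyclohex-2-en-1-ol, ring hydroxyl anti to the side chain | C[C@@]1(O)CC[C@@H](C(C)(C)O)C=C1 | intermediate
4 | (1R,2S,3S,4R)-2,3-epoxy-p-menthane-1,8-diol, oxirane syn to the ring hydroxyl | C[C@@]1(O)CC[C@@H](C(C)(C)O)[C@@H]2O[C@H]12 | intermediate
5 | (1R,2S,3S,4R)-2,3-epoxy-1,8-bis(triethylsilyloxy)-p-menthane | C[C@@]1(O[Si](CC)(CC)CC)CC[C@@H](C(C)(C)O[Si](CC)(CC)CC)[C@@H]2O[C@H]12 | intermediate
6 | bromomagnesium (1R,2R,3R,4S)-3-bromo-1,8-bis(triethylsilyloxy)-p-menthan-2-olate, C6–Br anti to C7–O | C[C@@]1(O[Si](CC)(CC)CC)CC[C@@H](C(C)(C)O[Si](CC)(CC)CC)[C@@H](Br)[C@@H]1O[Mg]Br | intermediate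
7 | (1R,2R,5R)-2-methyl-2-(triethylsilyloxy)-5-[2-(triethylsilyloxy)propan-2-yl]cyclopentane-1-carbaldehyde | O=C[C@@H]1[C@H](C(C)(C)O[Si](CC)(CC)CC)CC[C@@]1(C)O[Si](CC)(CC)CC | intermediate
8 | pseudoionone, (3E,5E)-6,10-dimethylundeca-3,5,9-trien-2-one | CC(C)=CCC/C(C)=C/C=C/C(C)=O | starting material
9 | (4E,6E)-3,7,11-trimethyldodeca-1,4,6,10-tetraen-3-ol, racemic | CC(C)=CCC/C(C)=C/C=C/C(C)(O)C=C | intermediate
10 | [(2E,4E,6E)-3,7,11-trimethyldodeca-2,4,6,10-tetraen-1-yl]triphenylphosphonium bromide | CC(C)=CCC/C(C)=C/C=C/C(C)=C/C[P+](c1ccccc1)(c1ccccc1)c1ccccc1.[Br-] | intermediate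
11 | (2E,4E,6E)-2,7-dimethylocta-2,4,6-trienedial | O=C/C(C)=C/C=C/C=C(C)/C=O | starting material
12 | C15 ylide, [(2E,4E,6E)-3,7,11-trimethyldodeca-2,4,6,10-tetraen-1-ylidene]triphenylphosphorane | CC(C)=CCC/C(C)=C/C=C/C(C)=C/C=P(c1ccccc1)(c1ccccc1)c1ccccc1 | intermediate
13 | 11′Z isomer of the C25 aldehyde, (2E,4E,6E,8Z,10E,12E,14E)-2,7,11,15,19-pentamethylicosa-2,4,6,8,10,12,14,18-octaenal | CC(C)=CCC/C(C)=C/C=C/C(C)=C/C=C\C(C)=C\C=C\C=C(C)\C=O | intermediate
14 | C25 aldehyde, (all-E)-2,7,11,15,19-pentamethylicosa-2,4,6,8,10,12,14,18-octaenal | CC(C)=CCC/C(C)=C/C=C/C(C)=C/C=C/C(C)=C/C=C/C=C(C)/C=O | intermediate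
15 | ethyl (2E)-4-(diethoxyphosphoryl)-2-methylbut-2-enoate | CCOC(=O)/C(C)=C/CP(=O)(OCC)OCC | starting material
16 | sodium salt of the carbanion of 15 | CCOC(=O)/C(C)=C/[CH-]P(=O)(OCC)OCC.[Na+] | intermediate
17 | C30 ester, ethyl (all-E)-2,6,11,15,19,23-hexamethyltetracosa-2,4,6,8,10,12,14,16,18,22-decaenoate | CC(C)=CCC/C(C)=C/C=C/C(C)=C/C=C/C(C)=C/C=C/C=C(C)/C=C/C=C(C)/C(=O)OCC | intermediate
18 | C30 alcohol, (all-E)-2,6,11,15,19,23-hexamethyltetracosa-2,4,6,8,10,12,14,16,18,22-decaen-1-ol | CC(C)=CCC/C(C)=C/C=C/C(C)=C/C=C/C(C)=C/C=C/C=C(C)/C=C/C=C(C)/CO | intermediate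
19 | C30 phosphonium bromide, [(all-E)-2,6,11,15,19,23-hexamethyltetracosa-2,4,6,8,10,12,14,16,18,22-decaen-1-yl]triphenylphosphonium bromide | CC(C)=CCC/C(C)=C/C=C/C(C)=C/C=C/C(C)=C/C=C/C=C(C)/C=C/C=C(C)/C[P+](c1ccccc1)(c1ccccc1)c1ccccc1.[Br-] | intermediate
20 | C30 ylide, the triphenylphosphorane of 19 | CC(C)=CCC/C(C)=C/C=C/C(C)=C/C=C/C(C)=C/C=C/C=C(C)/C=C/C=C(C)/C=P(c1ccccc1)(c1ccccc1)c1ccccc1 | intermediate
21 | (7Z,2R,5R,6R)-1,5-bis(triethylsilyloxy)-2,6-cyclolycopene | CC(C)=CCC/C(C)=C/C=C/C(C)=C/C=C/C(C)=C/C=C/C=C(C)/C=C/C=C(C)/C=C\[C@@H]1[C@H](C(C)(C)O[Si](CC)(CC)CC)CC[C@@]1(C)O[Si](CC)(CC)CC | intermediate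
22 | (all-E,2R,5R,6R)-1,5-bis(triethylsilyloxy)-2,6-cyclolycopene | CC(C)=CCC/C(C)=C/C=C/C(C)=C/C=C/C(C)=C/C=C/C=C(C)/C=C/C=C(C)/C=C/[C@@H]1[C@H](C(C)(C)O[Si](CC)(CC)CC)CC[C@@]1(C)O[Si](CC)(CC)CC | intermediate
23 | (all-E,2R,5R,6R)-2,6-cyclolycopene-1,5-diol, CNP0169920.2 | CC(C)=CCC/C(C)=C/C=C/C(C)=C/C=C/C(C)=C/C=C/C=C(C)/C=C/C=C(C)/C=C/[C@@H]1[C@H](C(C)(C)O)CC[C@@]1(C)O | target

**Totals**

Total step count: 13. Longest linear sequence: 8 steps (steps 6 to 13, from pseudoionone); the terpene branch is 7 steps (steps 1 to 5, 12, 13).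

**Steps most likely to fail**

1. Step 5. The reactive chair needs the C2 arm axial, so migration may be slow; re-closure to the oxirane, thermal loss of a silyl group at 80 °C and β-elimination in the product may then compete. The fallback sets out from 5 and comes back at 7, and it separates the two events. Compound 5 is opened with MgBr2·OEt2 in Et2O at −20 °C and quenched cold, to isolate the trans-bromohydrin F1. The shift is then driven from the leaving-group side by a monovalent silver salt (AgOTf, 2,6-di-tert-butylpyridine, CH2Cl2, −20 °C → rt), the classical silver-assisted semipinacol contraction of trans-2-halocycloalkanols, which should give 7 without heating.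

2. Step 12. The bulky C30 ylide may add slowly to an aldehyde flanked by two substituted ring carbons, which leaves time for epimerisation at C6 or for β-elimination of silanolate. The fallback sets out from 7 and 14 and comes back at 22, and it meets the hindered carbonyl with a small reagent first. Horner–Wadsworth–Emmons reaction of 7 with triethyl 3-methyl-4-phosphonocrotonate (LiN(SiMe3)2, THF, −78 → 0 °C) gives the C15 dienoate F2. Reduction with i-Bu2AlH gives the C15 dienol F3, and MnO2 oxidises it to the unhindered C15 dienal F4. In parallel 14 is reduced with NaBH4 to the C25 alcohol F5, converted with PPh3·HBr into the C25 phosphonium bromide F6 and deprotonated with NaN(SiMe3)2 to the C25 ylide F7. Wittig reaction of the ylide with F4 forms C11=C12, and the 11Z isomer of the bis-TES ether F8 is equilibrated thermally, as in step 12, to give 22.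

3. Step 2. The C1 cation may lose a proton instead of being captured by water, and acid may ionise the allylic C5 carbinol and scramble C5. The fallback sets out from 2 and comes back at 3, and it accepts the elimination. Compound 2 is isomerised under anhydrous, weakly acidic conditions (pyridinium p-toluenesulfonate, CH2Cl2, 0 °C) to the dienol (1R,4R)-p-mentha-2,8-dien-1-ol F9. Its isopropenyl group is then hydrated in the Markovnikov sense under neutral radical conditions by Mukaiyama hydration (Co(acac)2, PhSiH3, O2, i-PrOH; then Na2S2O3), which should leave the ring alkene and the C5 carbinol alone and give 3.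

**Further compounds**

F1 | step 5 | (1R,2R,3R,4S)-3-bromo-1,8-bis(triethylsilyloxy)-p-menthan-2-ol | C[C@@]1(O[Si](CC)(CC)CC)CC[C@@H](C(C)(C)O[Si](CC)(CC)CC)[C@@H](Br)[C@@H]1O
F2 | step 12 | ethyl (2E,4E)-3-methyl-5-{(1R,2R,5R)-2-methyl-2-(triethylsilyloxy)-5-[2-(triethylsilyloxy)propan-2-yl]cyclopentyl}penta-2,4-dienoate | CCOC(=O)/C=C(C)/C=C/[C@@H]1[C@H](C(C)(C)O[Si](CC)(CC)CC)CC[C@@]1(C)O[Si](CC)(CC)CC
F3 | step 12 | (2E,4E)-3-methyl-5-{(1R,2R,5R)-2-methyl-2-(triethylsilyloxy)-5-[2-(triethylsilyloxy)propan-2-yl]cyclopentyl}penta-2,4-dien-1-ol | OC/C=C(C)/C=C/[C@@H]1[C@H](C(C)(C)O[Si](CC)(CC)CC)CC[C@@]1(C)O[Si](CC)(CC)CC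
F4 | step 12 | (2E,4E)-3-methyl-5-{(1R,2R,5R)-2-methyl-2-(triethylsilyloxy)-5-[2-(triethylsilyloxy)propan-2-yl]cyclopentyl}penta-2,4-dienal | O=C/C=C(C)/C=C/[C@@H]1[C@H](C(C)(C)O[Si](CC)(CC)CC)CC[C@@]1(C)O[Si](CC)(CC)CC
F5 | step 12 | (all-E)-2,7,11,15,19-pentamethylicosa-2,4,6,8,10,12,14,18-octaen-1-ol | CC(C)=CCC/C(C)=C/C=C/C(C)=C/C=C/C(C)=C/C=C/C=C(C)/CO
F6 | step 12 | [(all-E)-2,7,11,15,19-pentamethylicosa-2,4,6,8,10,12,14,18-octaen-1-yl]triphenylphosphonium bromide | CC(C)=CCC/C(C)=C/C=C/C(C)=C/C=C/C(C)=C/C=C/C=C(C)/C[P+](c1ccccc1)(c1ccccc1)c1ccccc1.[Br-]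
F7 | step 12 | triphenylphosphorane (ylide) of F6 | CC(C)=CCC/C(C)=C/C=C/C(C)=C/C=C/C(C)=C/C=C/C=C(C)/C=P(c1ccccc1)(c1ccccc1)c1ccccc1
F8 | step 12 | (11Z,2R,5R,6R)-1,5-bis(triethylsilyloxy)-2,6-cyclolycopene | CC(C)=CCC/C(C)=C/C=C/C(C)=C/C=C/C(C)=C/C=C/C=C(C)/C=C\C=C(C)\C=C\[C@@H]1[C@H](C(C)(C)O[Si](CC)(CC)CC)CC[C@@]1(C)O[Si](CC)(CC)CC
F9 | step 2 | (1R,4R)-1-methyl-4-(prop-1-en-2-yl)cyclohex-2-en-1-ol | C[C@@]1(O)CC[C@@H](C(C)=C)C=C1
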